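**Retrosynthetic overview**
1. Target 23 ← DIBAL reduction of macrocyclic E-enoate 22. The only ring (14-membered) is closed in step 11 by intramolecular Horner–Wadsworth–Emmons olefination at the hydroxymethyl-bearing alkene.
2. The ring Z-alkene and the aldehyde arm ← Z-selective iodo-olefination of aldehyde 13, then B-alkyl Suzuki coupling.
3. The stereocentre and the E side-chain alkene ← Eschenmoser–Claisen rearrangement with 1,3-chirality transfer from (R)-allylic alcohol 9.
4. 9 ← Keck allylation and prenyl cross-metathesis on enal 5 ← SeO2 oxidation of ester 3.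
5. 3 ← SN2 coupling of geranyl chloride (source of the ring E-methyl alkene) with a zinc homoenolate.

Assumption: the SMILES is read literally (R stereocentre; ring alkenes 1E by CIP with ring carbons cis, 5Z, 11E; side chain 2E), and reagents sold as solutions (organozinc 2, Schwartz reagent, Grubbs II) count as commercial.

**Route**

Step 1
Reactants: 1 geranyl chloride; 2 (3-ethoxy-3-oxopropyl)zinc bromide
Product: 3 ethyl (5E)-6,10-dimethylundeca-5,9-dienoate
Conditions: CoBr2 (10 mol%), THF/NMP, −10 °C → rt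
Reagents that add atoms: (3-ethoxy-3-oxopropyl)zinc bromide 2, CCOC(=O)CC[Zn]Br
Why: Cobalt-catalysed allyl–alkylzinc cross-coupling is expected to proceed with SN2 (α) regiochemistry and retention of the E alkene, so the zinc homoenolate installs the three-carbon ester arm in one operation.

Step 2
Reactants: 3 ethyl (5E)-6,10-dimethylundeca-5,9-dienoate
Product: 5 ethyl (5E,9E)-6,10-dimethyl-11-oxoundeca-5,9-dienoate, via allylic alcohol 4 (not isolated)
Conditions: SeO2 (0.5 equiv), t-BuOOH, salicylic acid (cat.), CH2Cl2, rt; filter; MnO2, CH2Cl2, rt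
Reagents that add atoms: tert-butyl hydroperoxide, CC(C)(C)OO (oxygen relayed by selenium dioxide, O=[Se]=O)
Why: SeO2/t-BuOOH allylic oxidation (ene then [2,3] shift) attacks the E-methyl of the terminal trisubstituted alkene, and MnO2 oxidation of the allylic alcohol converges the crude mixture on the E-enal.

Step 3
Reactants: 5 ethyl (5E,9E)-6,10-dimethyl-11-oxoundeca-5,9-dienoate; 6 allyltributylstannane
Product: 7 ethyl (5E,9E,11R)-11-hydroxy-6,10-dimethyltetradeca-5,9,13-trienoate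
Conditions: (R)-BINOL (20 mol%), Ti(OiPr)4 (10 mol%), 4 Å MS, CH2Cl2, −20 °C; aq. NaHCO3
Reagents that add atoms: allyltributylstannane 6, C=CC[Sn](CCCC)(CCCC)CCCC
Why: In this Keck asymmetric allylation the (R)-BINOL–Ti(IV) Lewis acid directs the allylstannane to the Re face of the enal, setting the 11R carbinol (about 90–95% ee expected) while the ester is untouched.

Step 4
Reactants: 7 ethyl (5E,9E,11R)-11-hydroxy-6,10-dimethyltetradeca-5,9,13-trienoate; 8 2-methylbut-2-ene
Product: 9 ethyl (5E,9E,11R)-11-hydroxy-6,10,14-trimethylpentadeca-5,9,13-trienoate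
Conditions: Grubbs II (5 mol%), 2-methylbut-2-ene/CH2Cl2, 40 °C (sealed)
Reagents that add atoms: 2-methylbut-2-ene 8, CC=C(C)C
Why: Olefin cross-metathesis with excess 2-methylbut-2-ene converts only the monosubstituted alkene into the prenyl group, the trisubstituted alkenes being inert to the Ru carbene under these conditions.

Step 5
Reactants: 9 ethyl (5E,9E,11R)-11-hydroxy-6,10,14-trimethylpentadeca-5,9,13-trienoate; 10 N,N-dimethylacetamide dimethyl acetal
Product: 12 ethyl (5E,9R,10E)-9-[2-(dimethylamino)-2-oxoethyl]-6,10,14-trimethylpentadeca-5,10,13-trienoate, via ketene N,O-acetal 11 (not isolated)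
Conditions: MeC(OMe)2NMe2 (5 equiv), xylenes, 140 °C (−MeOH)
Reagents that add atoms: N,N-dimethylacetamide dimethyl acetal 10, CC(OC)(OC)N(C)C
Why: The Eschenmoser–Claisen [3,3] rearrangement runs through a chair transition state with the prenyl CH2 equatorial, transferring the 11R carbinol chirality suprafacially to the new 9R stereocentre and forming the 10E trisubstituted alkene.

Step 6
Reactants: 12 ethyl (5E,9R,10E)-9-[2-(dimethylamino)-2-oxoethyl]-6,10,14-trimethylpentadeca-5,10,13-trienoate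
Product: 13 ethyl (5E,9R,10E)-6,10,14-trimethyl-9-(2-oxoethyl)pentadeca-5,10,13-trienoate
Conditions: Cp2Zr(H)Cl (1.5 equiv), THF, rt, 20 min; SiO2/H2O
Reagents that add atoms: none
Why: Schwartz-reagent reduction of the tertiary amide stops at a zirconated hemiaminal that releases the aldehyde only on work-up, leaving the ethyl ester and the trisubstituted alkenes intact.

Step 7
Reactants: 13 ethyl (5E,9R,10E)-6,10,14-trimethyl-9-(2-oxoethyl)pentadeca-5,10,13-trienoate; 14 ethyltriphenylphosphonium iodide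
Product: 15 ethyl (5E,9R,10E)-9-[(2Z)-3-iodobut-2-en-1-yl]-6,10,14-trimethylpentadeca-5,10,13-trienoate
Conditions: 14, n-BuLi, THF, 0 °C; I2, −78 °C; NaHMDS, −20 °C; then 13, −78 → −20 °C
Reagents that add atoms: ethyltriphenylphosphonium iodide 14, CC[P+](c1ccccc1)(c1ccccc1)c1ccccc1.[I-]; iodine, II
Why: The Zhao α-iodoalkylidene Wittig olefination gives the (Z)-2-iodoalkene (iodine cis to the chain) under kinetic control, and the stereocentre is β to the aldehyde so it cannot epimerise.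

Step 8
Reactants: 15 ethyl (5E,9R,10E)-9-[(2Z)-3-iodobut-2-en-1-yl]-6,10,14-trimethylpentadeca-5,10,13-trienoate; 16 acrolein diethyl acetal
Product: 17 ethyl (5E,9R,10E)-9-[(2Z)-6,6-diethoxy-3-methylhex-2-en-1-yl]-6,10,14-trimethylpentadeca-5,10,13-trienoate
Conditions: 16, 9-BBN, THF, 0 °C → rt; then 15, PdCl2(dppf) (5 mol%), AsPh3, Cs2CO3, DMF/H2O, rt
Reagents that add atoms: acrolein diethyl acetal 16, C=CC(OCC)OCC
Why: B-alkyl Suzuki–Miyaura coupling of the in situ alkyl-9-BBN with the vinyl iodide proceeds with retention, fixing the Z trisubstituted alkene and delivering the masked aldehyde arm.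

Step 9
Reactants: 17 ethyl (5E,9R,10E)-9-[(2Z)-6,6-diethoxy-3-methylhex-2-en-1-yl]-6,10,14-trimethylpentadeca-5,10,13-trienoate; 18 diethyl chlorophosphite
Product: 20 ethyl (5E,9R,10E)-9-[(2Z)-6,6-diethoxy-3-methylhex-2-en-1-yl]-2-(diethoxyphosphoryl)-6,10,14-trimethylpentadeca-5,10,13-trienoate (C2 epimers), via phosphonite 19 (not isolated)
Conditions: LDA (1.1 equiv), THF, −78 °C; ClP(OEt)2, −78 °C → rt; then 30% H2O2, 0 °C
Reagents that add atoms: diethyl chlorophosphite 18, CCOP(Cl)OCC; hydrogen peroxide, OO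
Why: Enolate C-phosphinylation with the P(III) chloride followed by in situ oxidation gives the α-phosphono ester, whose new C2 centre (a mixture of epimers) is erased in step 11.

Step 10
Reactants: 20 ethyl (5E,9R,10E)-9-[(2Z)-6,6-diethoxy-3-methylhex-2-en-1-yl]-2-(diethoxyphosphoryl)-6,10,14-trimethylpentadeca-5,10,13-trienoate
Product: 21 ethyl (5E,9R,10E)-2-(diethoxyphosphoryl)-6,10,14-trimethyl-9-[(2Z)-3-methyl-6-oxohex-2-en-1-yl]pentadeca-5,10,13-trienoate (C2 epimers)
Conditions: PPTS, acetone/H2O (9:1), 50 °C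
Reagents that add atoms: water, O
Why: Mild acid-catalysed acetal hydrolysis frees the aldehyde while the phosphonate, the ester and the trisubstituted alkenes survive.

Step 11
Reactants: 21 ethyl (5E,9R,10E)-2-(diethoxyphosphoryl)-6,10,14-trimethyl-9-[(2Z)-3-methyl-6-oxohex-2-en-1-yl]pentadeca-5,10,13-trienoate
Product: 22 ethyl (1E,5Z,8R,11E)-5,11-dimethyl-8-[(2E)-6-methylhepta-2,5-dien-2-yl]cyclotetradeca-1,5,11-triene-1-carboxylate
Conditions: LiCl, DBU, MeCN, 1 mM (syringe-pump addition), rt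
Reagents that add atoms: none
Why: Intramolecular Horner–Wadsworth–Emmons olefination (Masamune–Roush conditions, high dilution) closes the 14-membered ring and gives the E-enoate, ester trans to the β-alkyl group, as is usual for α-alkyl phosphonoacetates.

Step 12
Reactants: 22 ethyl (1E,5Z,8R,11E)-5,11-dimethyl-8-[(2E)-6-methylhepta-2,5-dien-2-yl]cyclotetradeca-1,5,11-triene-1-carboxylate
Product: 23 [(1E,5Z,8R,11E)-5,11-dimethyl-8-[(2E)-6-methylhepta-2,5-dien-2-yl]cyclotetradeca-1,5,11-trien-1-yl]methanol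
Conditions: DIBAL-H (3 equiv), CH2Cl2, −78 → −20 °C; Rochelle salt
Reagents that add atoms: none
Why: DIBAL-H 1,2-reduction of the α,β-unsaturated ester gives the allylic alcohol without touching the isolated alkenes or the stereocentre.

**Compound list**
1 | geranyl chloride, (2E)-1-chloro-3,7-dimethylocta-2,6-diene | CC(C)=CCC/C(C)=C/CCl | starting material
2 | (3-ethoxy-3-oxopropyl)zinc bromide | CCOC(=O)CC[Zn]Br | starting material
3 | ethyl (5E)-6,10-dimethylundeca-5,9-dienoate | CCOC(=O)CCC/C=C(\C)CCC=C(C)C | intermediate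
4 | ethyl (5E,9E)-11-hydroxy-6,10-dimethylundeca-5,9-dienoate | CCOC(=O)CCC/C=C(\C)CC/C=C(\C)CO | intermediate
5 | ethyl (5E,9E)-6,10-dimethyl-11-oxoundeca-5,9-dienoate | CCOC(=O)CCC/C=C(\C)CC/C=C(\C)C=O | intermediate
6 | allyltributylstannane | C=CC[Sn](CCCC)(CCCC)CCCC | starting material
7 | ethyl (5E,9E,11R)-11-hydroxy-6,10-dimethyltetradeca-5,9,13-trienoate | CCOC(=O)CCC/C=C(\C)CC/C=C(\C)[C@H](O)CC=C | intermediate
8 | 2-methylbut-2-ene | CC=C(C)C | starting material
9 | ethyl (5E,9E,11R)-11-hydroxy-6,10,14-trimethylpentadeca-5,9,13-trienoate | CCOC(=O)CCC/C=C(\C)CC/C=C(\C)[C@H](O)CC=C(C)C | intermediate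
10 | N,N-dimethylacetamide dimethyl acetal | CC(OC)(OC)N(C)C | starting material
11 | ethyl (5E,9E,11R)-11-{[1-(dimethylamino)ethenyl]oxy}-6,10,14-trimethylpentadeca-5,9,13-trienoate (ketene N,O-acetal) | CCOC(=O)CCC/C=C(\C)CC/C=C(\C)[C@H](OC(=C)N(C)C)CC=C(C)C | intermediate
12 | ethyl (5E,9R,10E)-9-[2-(dimethylamino)-2-oxoethyl]-6,10,14-trimethylpentadeca-5,10,13-trienoate | CCOC(=O)CCC/C=C(\C)CC[C@H](CC(=O)N(C)C)/C(C)=C/CC=C(C)C | intermediate
13 | ethyl (5E,9R,10E)-6,10,14-trimethyl-9-(2-oxoethyl)pentadeca-5,10,13-trienoate | CCOC(=O)CCC/C=C(\C)CC[C@H](CC=O)/C(C)=C/CC=C(C)C | intermediate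
14 | ethyltriphenylphosphonium iodide | CC[P+](c1ccccc1)(c1ccccc1)c1ccccc1.[I-] | starting material
15 | ethyl (5E,9R,10E)-9-[(2Z)-3-iodobut-2-en-1-yl]-6,10,14-trimethylpentadeca-5,10,13-trienoate | CCOC(=O)CCC/C=C(\C)CC[C@H](C/C=C(/C)I)/C(C)=C/CC=C(C)C | intermediate
16 | acrolein diethyl acetal, 3,3-diethoxyprop-1-ene | C=CC(OCC)OCC | starting material
17 | ethyl (5E,9R,10E)-9-[(2Z)-6,6-diethoxy-3-methylhex-2-en-1-yl]-6,10,14-trimethylpentadeca-5,10,13-trienoate | CCOC(=O)CCC/C=C(\C)CC[C@H](C/C=C(/C)CCC(OCC)OCC)/C(C)=C/CC=C(C)C | intermediate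
18 | diethyl chlorophosphite | CCOP(Cl)OCC | starting material
19 | ethyl (5E,9R,10E)-2-(diethoxyphosphanyl)-9-[(2Z)-6,6-diethoxy-3-methylhex-2-en-1-yl]-6,10,14-trimethylpentadeca-5,10,13-trienoate (C2 epimers) | CCOC(=O)C(P(OCC)OCC)CC/C=C(\C)CC[C@H](C/C=C(/C)CCC(OCC)OCC)/C(C)=C/CC=C(C)C | intermediate
20 | ethyl (5E,9R,10E)-9-[(2Z)-6,6-diethoxy-3-methylhex-2-en-1-yl]-2-(diethoxyphosphoryl)-6,10,14-trimethylpentadeca-5,10,13-trienoate (C2 epimers) | CCOC(=O)C(P(=O)(OCC)OCC)CC/C=C(\C)CC[C@H](C/C=C(/C)CCC(OCC)OCC)/C(C)=C/CC=C(C)C | intermediate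
21 | ethyl (5E,9R,10E)-2-(diethoxyphosphoryl)-6,10,14-trimethyl-9-[(2Z)-3-methyl-6-oxohex-2-en-1-yl]pentadeca-5,10,13-trienoate (C2 epimers) | CCOC(=O)C(P(=O)(OCC)OCC)CC/C=C(\C)CC[C@H](C/C=C(/C)CCC=O)/C(C)=C/CC=C(C)C | intermediate
22 | ethyl (1E,5Z,8R,11E)-5,11-dimethyl-8-[(2E)-6-methylhepta-2,5-dien-2-yl]cyclotetradeca-1,5,11-triene-1-carboxylate | CC(C)=CC/C=C(\C)[C@H]1C/C=C(/C)CC/C=C(/C(=O)OCC)CC/C=C(\C)CC1 | intermediate
23 | [(1E,5Z,8R,11E)-5,11-dimethyl-8-[(2E)-6-methylhepta-2,5-dien-2-yl]cyclotetradeca-1,5,11-trien-1-yl]methanol | CC(C)=CC/C=C(\C)[C@H]1C/C=C(/C)CC/C=C(/CO)CC/C=C(\C)CC1 | target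

**Totals and risks**
Total step count: 12. Longest linear sequence: 12 (fully linear from geranyl chloride 1).

The three steps most likely to fail are steps 1, 2 and 11.

Step 1 (cobalt-catalysed allyl–alkylzinc coupling; the risk is SN2' attack or a sluggish organozinc halide). The fallback sets out from 1 and comes back at 3, replacing the zinc homoenolate by a Grignard coupling and oxidation-state adjustment. Geranyl chloride 1 is coupled with commercial (1,3-dioxan-2-ylethyl)magnesium bromide under copper catalysis (Li2CuCl4 cat., THF, −20 → 0 °C, SN2-selective for primary allylic halides) to give 2-[(4E)-5,9-dimethyldeca-4,8-dien-1-yl]-1,3-dioxane F1. Acid hydrolysis (2 M HCl, THF, 40 °C) gives (5E)-6,10-dimethylundeca-5,9-dienal F2. Pinnick oxidation (NaClO2, NaH2PO4, 2-methylbut-2-ene, t-BuOH/H2O) gives (5E)-6,10-dimethylundeca-5,9-dienoic acid F3. Esterification (EtI, K2CO3, DMF) returns 3.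

Step 2 (SeO2 oxidation; the risk is competing oxidation at the internal trisubstituted alkene and low yield). The fallback sets out from 3 and comes back at 5, replacing allylic C–H oxidation by terminal-alkene cleavage and re-olefination. Terminal-selective bromohydrin formation on 3 (NBS, THF/H2O, 0 °C) gives ethyl (5E)-9-bromo-10-hydroxy-6,10-dimethylundec-5-enoate F4. Ring closure (K2CO3, EtOH) gives ethyl (5E)-8-(3,3-dimethyloxiran-2-yl)-6-methyloct-5-enoate F5. Periodic acid cleavage (H5IO6, THF/H2O, 0 °C) gives ethyl (5E)-6-methyl-9-oxonon-5-enoate F6. An E-selective stabilised Wittig reaction with 2-(triphenylphosphoranylidene)propanal (toluene, 90 °C) returns enal 5.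

Step 11 (macrocyclic Horner–Wadsworth–Emmons; the risk is oligomerisation or poor E/Z control in the ring). The fallback sets out from 17 and comes back at 22, replacing the phosphonate olefination by a samarium Reformatsky macrocyclisation and elimination. α-Bromination of 17 (LDA, THF, −78 °C; CBr4) gives ethyl (5E,9R,10E)-2-bromo-9-[(2Z)-6,6-diethoxy-3-methylhex-2-en-1-yl]-6,10,14-trimethylpentadeca-5,10,13-trienoate F7. Acetal hydrolysis (PPTS, acetone/H2O) gives ethyl (5E,9R,10E)-2-bromo-6,10,14-trimethyl-9-[(2Z)-3-methyl-6-oxohex-2-en-1-yl]pentadeca-5,10,13-trienoate F8. SmI2 (THF, high dilution, −78 → 0 °C) closes the ring to ethyl (5Z,8R,11E)-2-hydroxy-5,11-dimethyl-8-[(2E)-6-methylhepta-2,5-dien-2-yl]cyclotetradeca-5,11-diene-1-carboxylate F9. Mesylation (MsCl, Et3N) gives ethyl (5Z,8R,11E)-2-(methanesulfonyloxy)-5,11-dimethyl-8-[(2E)-6-methylhepta-2,5-dien-2-yl]cyclotetradeca-5,11-diene-1-carboxylate F10. E1cB elimination with DBU returns the E-enoate 22.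

**Further compounds**
F1 | step 1 | 2-[(4E)-5,9-dimethyldeca-4,8-dien-1-yl]-1,3-dioxane | CC(C)=CCC/C(C)=C/CCCC1OCCCO1
F2 | step 1 | (5E)-6,10-dimethylundeca-5,9-dienal | CC(C)=CCC/C(C)=C/CCCC=O
F3 | step 1 | (5E)-6,10-dimethylundeca-5,9-dienoic acid | CC(C)=CCC/C(C)=C/CCCC(=O)O
F4 | step 2 | ethyl (5E)-9-bromo-10-hydroxy-6,10-dimethylundec-5-enoate (racemic) | CCOC(=O)CCC/C=C(\C)CCC(Br)C(C)(C)O
F5 | step 2 | ethyl (5E)-8-(3,3-dimethyloxiran-2-yl)-6-methyloct-5-enoate (racemic) | CCOC(=O)CCC/C=C(\C)CCC1OC1(C)C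
F6 | step 2 | ethyl (5E)-6-methyl-9-oxonon-5-enoate | CCOC(=O)CCC/C=C(\C)CCC=O
F7 | step 11 | ethyl (5E,9R,10E)-2-bromo-9-[(2Z)-6,6-diethoxy-3-methylhex-2-en-1-yl]-6,10,14-trimethylpentadeca-5,10,13-trienoate (C2 epimers) | CCOC(=O)C(Br)CC/C=C(\C)CC[C@H](C/C=C(/C)CCC(OCC)OCC)/C(C)=C/CC=C(C)C
F8 | step 11 | ethyl (5E,9R,10E)-2-bromo-6,10,14-trimethyl-9-[(2Z)-3-methyl-6-oxohex-2-en-1-yl]pentadeca-5,10,13-trienoate (C2 epimers) | CCOC(=O)C(Br)CC/C=C(\C)CC[C@H](C/C=C(/C)CCC=O)/C(C)=C/CC=C(C)C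
F9 | step 11 | ethyl (5Z,8R,11E)-2-hydroxy-5,11-dimethyl-8-[(2E)-6-methylhepta-2,5-dien-2-yl]cyclotetradeca-5,11-diene-1-carboxylate (diastereomer mixture at C1/C2) | CC(C)=CC/C=C(\C)[C@H]1C/C=C(/C)CCC(O)C(C(=O)OCC)CC/C=C(\C)CC1
F10 | step 11 | ethyl (5Z,8R,11E)-2-(methanesulfonyloxy)-5,11-dimethyl-8-[(2E)-6-methylhepta-2,5-dien-2-yl]cyclotetradeca-5,11-diene-1-carboxylate (diastereomer mixture at C1/C2) | CC(C)=CC/C=C(\C)[C@H]1C/C=C(/C)CCC(OS(C)(=O)=O)C(C(=O)OCC)CC/C=C(\C)CC1
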